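## Retrosynthetic overview

Labdane numbering is used (C17 exocyclic methylene, C18 methyl and C19 carboxyl on C4, C20 methyl on C10).

1. The (13Z)-γ-hydroxy acid is made last, from a C12 aldehyde by catalytic asymmetric propiolate addition (sets C12) and syn-cuprate addition followed by saponification. C17 comes from a C8 ketone by Wittig methylenation.
2. C5 and C4 are set in one event by dissolving-metal reductive methylation of a C4=C5 enoate (H and CH3 both enter anti to C20), so the ring closure must leave C5 sp2.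
3. Key disconnection C5–C6 (closes ring B). C5 is the β-carbon of the C19 carboxyl, and C6 is the β-carbon of C8, the ring B carbon whose exocyclic methylene C17 is a masked carbonyl. C5–C6 is therefore a β,β′ link between two carbonyls (1,6-relationship C19…C8), made by palladium-catalysed coupling of a C8 cyclopropanol (ketone homoenolate) with the C5 enol triflate of the ring A β-keto ester.
4. Ring A is bought. Its quaternary C10 and the C9 branch come from an Ireland–Claisen rearrangement that relays a catalytically set C4 carbinol centre to C10. C5, C4 and C9 then follow from C10 by substrate control.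
5. Ring order: A (purchased), then B (step 8). The 15,12-lactone is never closed on purpose.

Key step: step 8

Assumption: the target is the ring-opened form of a butenolide and relactonises under acid, so it is liberated last, at 0 °C and about pH 5, and isolated without heating.

Remark: C10 is an uncontrolled centre in 3, 4 and 6 (erased in step 4); C9 is an epimer mixture in 9–17 (set in step 10); C8 is an alcohol epimer mixture in 16.

## Route

Step 1
Reactants: 1 tert-butyl 2-oxocyclohexane-1-carboxylate
Product: 3 tert-butyl 3-methyl-2-oxocyclohexane-1-carboxylate, via dilithium dienolate 2 (not isolated)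
Conditions: LiN(iPr)2 (2.2 equiv), THF, −78 to 0 °C; MeI (1.05 equiv), −78 °C; aq. HCl
Reagents that add atoms: iodomethane CI
Why: Huckin–Weiler γ-alkylation, in which the β-keto ester dianion reacts at its more basic γ-carbon (C10) so that methylation is regioselective; the new centre is uncontrolled, which is harmless because C10 is made planar again in step 4.

Step 2
Reactants: 3 tert-butyl 3-methyl-2-oxocyclohexane-1-carboxylate
Product: 4 tert-butyl (1R)-1-hydroxy-3-methyl-2-oxocyclohexane-1-carboxylate
Conditions: Ni(ClO4)2·6H2O (10 mol %), DBFOX-Ph ligand (11 mol %; enantiomer that gives 1R), 3-phenyl-2-(phenylsulfonyl)oxaziridine (1.2 equiv), 4 Å MS, CH2Cl2, 20 °C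
Reagents that add atoms: 3-phenyl-2-(phenylsulfonyl)oxaziridine O=S(=O)(N1OC1c1ccccc1)c1ccccc1
Why: Catalytic enantioselective α-hydroxylation of a β-keto ester, in which the two-point-bound nickel enolate exposes one face to the electrophilic oxygen of the oxaziridine, so the C4 carbinol centre (1R) is set by catalyst control irrespective of the remote C10 methyl.

Step 3
Reactants: 4 tert-butyl (1R)-1-hydroxy-3-methyl-2-oxocyclohexane-1-carboxylate; 5 3-(1,3-dioxolan-2-yl)propanoic acid
Product: 6 (1R)-1-(tert-butoxycarbonyl)-3-methyl-2-oxocyclohexyl 3-(1,3-dioxolan-2-yl)propanoate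
Conditions: DCC (1.5 equiv), DMAP (0.3 equiv), CH2Cl2, 0 to 20 °C
Reagents that add atoms: none
Why: Steglich esterification (carbodiimide activation with acyl transfer by DMAP) should acylate the hindered tertiary α-ketol under neutral conditions that avoid α-ketol rearrangement, and it touches no stereocentre.

Step 4
Reactants: 6 (1R)-1-(tert-butoxycarbonyl)-3-methyl-2-oxocyclohexyl 3-(1,3-dioxolan-2-yl)propanoate
Product: 7 tert-butyl (1R)-2-[(tert-butyldimethylsilyl)oxy]-1-{[3-(1,3-dioxolan-2-yl)propanoyl]oxy}-3-methylcyclohex-2-ene-1-carboxylate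
Conditions: TBSOTf (1.2 equiv), Et3N (2.0 equiv), CH2Cl2, −78 to 0 °C
Reagents that add atoms: tert-butyldimethylsilyl trifluoromethanesulfonate CC(C)(C)[Si](C)(C)OS(=O)(=O)C(F)(F)F
Why: Soft enolisation with O-silylation (silyl triflate and amine base) can only enolise the ketone toward C10 because C4 is fully substituted, which gives the tetrasubstituted enol ether needed as the allyl component of step 5 and erases the uncontrolled C10 centre.

Step 5
Reactants: 7 tert-butyl (1R)-2-[(tert-butyldimethylsilyl)oxy]-1-{[3-(1,3-dioxolan-2-yl)propanoyl]oxy}-3-methylcyclohex-2-ene-1-carboxylate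
Product: 11 tert-butyl (3R)-2-[(tert-butyldimethylsilyl)oxy]-3-[3-(1,3-dioxolan-2-yl)-1-methoxy-1-oxopropan-2-yl]-3-methylcyclohex-1-ene-1-carboxylate, via trimethylsilyl ketene acetal 8 (not isolated), via trimethylsilyl ester 9 (not isolated), via carboxylic acid 10 (not isolated)
Conditions: LiN(iPr)2 (1.3 equiv), TMSCl–Et3N (1.6 equiv), THF, −78 °C, then 20 to 60 °C; pH 5 aqueous work-up; TMSCHN2 (1.5 equiv), toluene–MeOH 4:1, 0 °C
Reagents that add atoms: (trimethylsilyl)diazomethane C[Si](C)(C)C=[N+]=[N-]
Why: Ireland–Claisen rearrangement, in which the silyl ketene acetal of the tertiary allylic ester undergoes a suprafacial [3,3] shift that forms C9–C10 on the face that carried the C4–O bond, so the C4 carbinol chirality is relayed to the quaternary C10 while C4=C5 becomes a conjugated β-silyloxy enoate (the driving force); C9 forms as an epimer mixture that is corrected in step 10, and the acid is capped as its methyl ester.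

Step 6
Reactants: 11 tert-butyl (3R)-2-[(tert-butyldimethylsilyl)oxy]-3-[3-(1,3-dioxolan-2-yl)-1-methoxy-1-oxopropan-2-yl]-3-methylcyclohex-1-ene-1-carboxylate
Product: 12 tert-butyl (3R)-2-[(tert-butyldimethylsilyl)oxy]-3-[2-(1,3-dioxolan-2-yl)-1-(1-hydroxycyclopropyl)ethyl]-3-methylcyclohex-1-ene-1-carboxylate
Conditions: EtMgBr (3.2 equiv, slow addition), Ti(OiPr)4 (0.5 equiv), THF, 0 to 20 °C
Reagents that add atoms: ethylmagnesium bromide CC[Mg]Br
Why: Kulinkovich cyclopropanation, in which the titanacyclopropane formed from EtMgBr and Ti(OiPr)4 converts the methyl ester into the cyclopropanol (C6 and C7 both come from the Grignard reagent), while the hindered, vinylogous tert-butyl ester should not react.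

Step 7
Reactants: 12 tert-butyl (3R)-2-[(tert-butyldimethylsilyl)oxy]-3-[2-(1,3-dioxolan-2-yl)-1-(1-hydroxycyclopropyl)ethyl]-3-methylcyclohex-1-ene-1-carboxylate
Product: 13 tert-butyl (3R)-3-[2-(1,3-dioxolan-2-yl)-1-(1-hydroxycyclopropyl)ethyl]-3-methyl-2-{[(trifluoromethyl)sulfonyl]oxy}cyclohex-1-ene-1-carboxylate
Conditions: CsF (2.0 equiv), PhNTf2 (1.2 equiv), DME, 20 °C
Reagents that add atoms: N-phenylbis(trifluoromethanesulfonimide) O=S(=O)(N(c1ccccc1)S(=O)(=O)C(F)(F)F)C(F)(F)F
Why: Fluoride-triggered exchange of a silyl enol ether for an enol triflate, in which CsF unmasks the β-keto ester enolate regiospecifically and PhNTf2 traps it on oxygen, without touching the far less acidic cyclopropanol.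

Step 8
Reactants: 13 tert-butyl (3R)-3-[2-(1,3-dioxolan-2-yl)-1-(1-hydroxycyclopropyl)ethyl]-3-methyl-2-{[(trifluoromethyl)sulfonyl]oxy}cyclohex-1-ene-1-carboxylate
Product: 14 tert-butyl (4aR)-5-[(1,3-dioxolan-2-yl)methyl]-4a-methyl-6-oxo-2,3,4,4a,5,6,7,8-octahydronaphthalene-1-carboxylate
Conditions: Pd(OAc)2 (10 mol %), XPhos (20 mol %), Cs2CO3 (2.0 equiv), toluene, 80 °C
Reagents that add atoms: none
Why: Zerovalent palladium inserts into the C5–OTf bond of the β-triflyloxy enoate, the cyclopropanol binds as a palladium alkoxide, strain-driven β-carbon elimination opens the three-membered ring to the palladium homoenolate (Pd–C6H2–C7H2–C8=O; the two ring CH2 groups are equivalent, so there is no regiochemical choice) and C(sp2)–C(sp3) reductive elimination forms C5–C6. The closest known reaction type is the palladium-catalysed ring-opening cross-coupling of cyclopropanols (ketone homoenolates) with aryl and alkenyl halides or triflates, which is also known in intramolecular ring-forming versions. Ring B (C5–C6–C7–C8–C9–C10) is closed by reductive elimination from a seven-membered palladacycle, formally a 6-exo closure onto the enol triflate carbon with C4=C5 staying exocyclic to the new ring. No stereocentre is created at C5, which deliberately stays sp2 so that its hydrogen can be delivered anti to C20 in step 9; C10 is untouched, and C9, now α to the C8 ketone, is left as an epimer mixture to be set thermodynamically in step 10. The selectivity needed is reductive elimination over β-hydride elimination of the alkylpalladium (which would give the vinyl ketone and the detriflated enoate); it should be secured by the bulky biaryl phosphine, by chelation of palladium by the C8 carbonyl and by the quaternary C10, which holds C6 next to C5. In one operation the step closes the carbocyclic core, unmasks the C8 carbonyl that becomes C17, makes C9 correctable and leaves the C4=C5 enoate needed to install C5 and C4 together.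

Step 9
Reactants: 14 tert-butyl (4aR)-5-[(1,3-dioxolan-2-yl)methyl]-4a-methyl-6-oxo-2,3,4,4a,5,6,7,8-octahydronaphthalene-1-carboxylate
Product: 16 tert-butyl 12,12-(ethylenedioxy)-8-hydroxy-13,14,15,16,17-pentanorlabdan-19-oate, via dilithium alkoxide enolate 15 (not isolated)
Conditions: Li (10 equiv), NH3(l)–THF, t-BuOH (2.2 equiv), −78 °C; isoprene; MeI (10 equiv), −78 to −33 °C; H2O
Reagents that add atoms: iodomethane CI
Why: Dissolving-metal (Birch-type) reductive alkylation of an α,β-unsaturated ester, in which C5 is protonated axially on the α-face, anti to the C20 methyl (trans ring fusion), and the resulting ester enolate is methylated from the same less hindered α-face, so that C18 becomes equatorial and the ester C19 axial; the C8 ketone is reduced to the alcohol in the same pot and is restored in step 10.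

Step 10
Reactants: 16 tert-butyl 12,12-(ethylenedioxy)-8-hydroxy-13,14,15,16,17-pentanorlabdan-19-oate
Product: 18 tert-butyl 12,12-(ethylenedioxy)-8-oxo-13,14,15,16,17-pentanorlabdan-19-oate, via C9-epimeric 8-ketone mixture 17 (not isolated)
Conditions: Dess–Martin periodinane (1.5 equiv), NaHCO3, CH2Cl2, 20 °C; then NaOMe (0.2 equiv), MeOH, 20 °C
Reagents that add atoms: none
Why: Dess–Martin oxidation returns the C8 ketone, and base-mediated epimerisation through the C8 enolate (thermodynamic control, now with a chair ring B carrying axial H-5) should place the C9 side chain equatorial, which is the natural configuration.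

Step 11
Reactants: 18 tert-butyl 12,12-(ethylenedioxy)-8-oxo-13,14,15,16,17-pentanorlabdan-19-oate
Product: 19 tert-butyl 12,12-(ethylenedioxy)-13,14,15,16-tetranorlabd-8(17)-en-19-oate
Conditions: Ph3PCH3Br (3.0 equiv), KOtBu (2.8 equiv), toluene, 20 to 80 °C
Reagents that add atoms: methyltriphenylphosphonium bromide C[P+](c1ccccc1)(c1ccccc1)c1ccccc1.[Br-]
Why: Wittig methylenation of the hindered C8 ketone installs C17, and because C9 already sits at its thermodynamic configuration the basic ylide should not erode it.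

Step 12
Reactants: 19 tert-butyl 12,12-(ethylenedioxy)-13,14,15,16-tetranorlabd-8(17)-en-19-oate
Product: 20 tert-butyl 12-oxo-13,14,15,16-tetranorlabd-8(17)-en-19-oate
Conditions: 2 M aq. HCl–THF (1:4), 20 °C
Reagents that add atoms: water O
Why: Acid-catalysed acetal hydrolysis liberates the C12 aldehyde under conditions (dilute aqueous acid, room temperature) that should leave the tert-butyl ester and the 1,1-disubstituted alkene intact.

Step 13
Reactants: 20 tert-butyl 12-oxo-13,14,15,16-tetranorlabd-8(17)-en-19-oate; 21 methyl propiolate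
Product: 22 19-tert-butyl 15-methyl (12S)-12-hydroxy-16-norlabd-8(17)-en-13-yne-15,19-dioate
Conditions: Me2Zn (3.0 equiv), ProPhenol ligand (20 mol %; enantiomer that gives 12S), Ph3PO (40 mol %), toluene, 4 °C
Reagents that add atoms: none
Why: Catalytic enantioselective alkynylation of an aldehyde (dinuclear zinc–ProPhenol catalysis) adds the zinc acetylide of methyl propiolate and sets C12 by catalyst control, the nearest ring stereocentre (C9) being β to the carbonyl and too remote to compete.

Step 14
Reactants: 22 19-tert-butyl 15-methyl (12S)-12-hydroxy-16-norlabd-8(17)-en-13-yne-15,19-dioate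
Product: 24 (12S)-12-hydroxy-15-methoxy-15-oxo-16-norlabd-8(17)-en-13-yn-19-oic acid, via bis(trimethylsilyl) derivative 23 (not isolated)
Conditions: TMSOTf (4 equiv), 2,6-lutidine (6 equiv), CH2Cl2, 0 °C; then 10% aq. citric acid–THF, 20 °C
Reagents that add atoms: none
Why: Silyl triflate-mediated tert-butyl ester cleavage (alkyl–oxygen fission to isobutene, buffered by 2,6-lutidine) frees the hindered axial C19 acid without protic acid that could isomerise the exocyclic alkene, and it is placed before any butenolide can form so that no enolisable γ-lactone meets the silyl triflate.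

Step 15
Reactants: 24 (12S)-12-hydroxy-15-methoxy-15-oxo-16-norlabd-8(17)-en-13-yn-19-oic acid
Product: 27 (4S,5R,9S,10R,12S,13Z)-12-hydroxylabda-8(17),13-diene-15,19-dioic acid, via (13Z)-hydroxy enoate methyl ester 25 (not isolated), via dilithium dicarboxylate 26 (not isolated)
Conditions: Me2CuLi (5 equiv, from CuI and MeLi), THF, −78 °C; MeOH quench at −78 °C, aq. NH4Cl–NH3 work-up; LiOH (6 equiv), THF–H2O, 0 to 20 °C; 0.5 M HCl to pH 5 at 0 °C
Reagents that add atoms: lithium dimethylcuprate [Li+].C[Cu-]C; lithium hydroxide [Li+].[OH-]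
Why: Organocuprate conjugate addition to the ynoate is a syn-carbometalation, so methyl enters at C13 and low-temperature protonation with retention gives the 13Z enoate (C12 and C15 cis); lithium hydroxide saponification, which also opens any butenolide formed by lactonisation, then gives the dicarboxylate, and cold acidification to pH 5 should release the diacid without relactonisation.

## Compound list

1 | tert-butyl 2-oxocyclohexane-1-carboxylate | O=C1CCCCC1C(=O)OC(C)(C)C | starting material
2 | dilithium dienolate (dianion) of 1 | [Li+].[Li+].CC(C)(C)OC([O-])=C1CCCC=C1[O-] | intermediate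
3 | tert-butyl 3-methyl-2-oxocyclohexane-1-carboxylate (racemic, diastereomer and enol mixture) | CC1CCCC(C(=O)OC(C)(C)C)C1=O | intermediate
4 | tert-butyl (1R)-1-hydroxy-3-methyl-2-oxocyclohexane-1-carboxylate (C3 epimers) | CC1CCC[C@](O)(C(=O)OC(C)(C)C)C1=O | intermediate
5 | 3-(1,3-dioxolan-2-yl)propanoic acid | OC(=O)CCC1OCCO1 | starting material
6 | (1R)-1-(tert-butoxycarbonyl)-3-methyl-2-oxocyclohexyl 3-(1,3-dioxolan-2-yl)propanoate (C3 epimers) | CC1CCC[C@](OC(=O)CCC2OCCO2)(C(=O)OC(C)(C)C)C1=O | intermediate
7 | tert-butyl (1R)-2-[(tert-butyldimethylsilyl)oxy]-1-{[3-(1,3-dioxolan-2-yl)propanoyl]oxy}-3-methylcyclohex-2-ene-1-carboxylate | CC1=C(O[Si](C)(C)C(C)(C)C)[C@@](OC(=O)CCC2OCCO2)(C(=O)OC(C)(C)C)CCC1 | intermediate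
8 | trimethylsilyl ketene acetal of 7 | CC1=C(O[Si](C)(C)C(C)(C)C)[C@@](OC(O[Si](C)(C)C)=CCC2OCCO2)(C(=O)OC(C)(C)C)CCC1 | intermediate
9 | trimethylsilyl ester of 10 (C10 R, C9 epimers) | CC(C)(C)OC(=O)C1=C(O[Si](C)(C)C(C)(C)C)[C@](C)(CCC1)C(CC2OCCO2)C(=O)O[Si](C)(C)C | intermediate
10 | (2RS)-2-{(1R)-3-(tert-butoxycarbonyl)-2-[(tert-butyldimethylsilyl)oxy]-1-methylcyclohex-2-en-1-yl}-3-(1,3-dioxolan-2-yl)propanoic acid | CC(C)(C)OC(=O)C1=C(O[Si](C)(C)C(C)(C)C)[C@](C)(CCC1)C(CC2OCCO2)C(=O)O | intermediate
11 | tert-butyl (3R)-2-[(tert-butyldimethylsilyl)oxy]-3-[3-(1,3-dioxolan-2-yl)-1-methoxy-1-oxopropan-2-yl]-3-methylcyclohex-1-ene-1-carboxylate (C9 epimers) | CC(C)(C)OC(=O)C1=C(O[Si](C)(C)C(C)(C)C)[C@](C)(CCC1)C(CC2OCCO2)C(=O)OC | intermediate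
12 | tert-butyl (3R)-2-[(tert-butyldimethylsilyl)oxy]-3-[2-(1,3-dioxolan-2-yl)-1-(1-hydroxycyclopropyl)ethyl]-3-methylcyclohex-1-ene-1-carboxylate (C9 epimers) | CC(C)(C)OC(=O)C1=C(O[Si](C)(C)C(C)(C)C)[C@](C)(CCC1)C(CC2OCCO2)C3(O)CC3 | intermediate
13 | tert-butyl (3R)-3-[2-(1,3-dioxolan-2-yl)-1-(1-hydroxycyclopropyl)ethyl]-3-methyl-2-{[(trifluoromethyl)sulfonyl]oxy}cyclohex-1-ene-1-carboxylate (C9 epimers) | CC(C)(C)OC(=O)C1=C(OS(=O)(=O)C(F)(F)F)[C@](C)(CCC1)C(CC2OCCO2)C3(O)CC3 | intermediate
14 | tert-butyl (4aR)-5-[(1,3-dioxolan-2-yl)methyl]-4a-methyl-6-oxo-2,3,4,4a,5,6,7,8-octahydronaphthalene-1-carboxylate (C4=C5 enoate, C8 ketone, C9 epimers) | CC(C)(C)OC(=O)C1=C2CCC(=O)C(CC3OCCO3)[C@@]2(C)CCC1 | intermediate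
15 | dilithium C8-alkoxide C4-ester enolate (H-5 anti to C20) | [Li+].[Li+].[O-]C1CC[C@@H]2[C@](C)(CCCC2=C([O-])OC(C)(C)C)C1CC3OCCO3 | intermediate
16 | tert-butyl 12,12-(ethylenedioxy)-8-hydroxy-13,14,15,16,17-pentanorlabdan-19-oate (C4, C5, C10 as in the target; C8 and C9 epimers) | OC1CC[C@@H]2[C@](C)(CCC[C@]2(C)C(=O)OC(C)(C)C)C1CC3OCCO3 | intermediate
17 | tert-butyl 12,12-(ethylenedioxy)-8-oxo-13,14,15,16,17-pentanorlabdan-19-oate, C9 epimer mixture | O=C1CC[C@@H]2[C@](C)(CCC[C@]2(C)C(=O)OC(C)(C)C)C1CC3OCCO3 | intermediate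
18 | tert-butyl 12,12-(ethylenedioxy)-8-oxo-13,14,15,16,17-pentanorlabdan-19-oate (C9 side chain equatorial, as in the target) | O=C1CC[C@@H]2[C@](C)(CCC[C@]2(C)C(=O)OC(C)(C)C)[C@H]1CC3OCCO3 | intermediate
19 | tert-butyl 12,12-(ethylenedioxy)-13,14,15,16-tetranorlabd-8(17)-en-19-oate | C=C1CC[C@@H]2[C@](C)(CCC[C@]2(C)C(=O)OC(C)(C)C)[C@H]1CC3OCCO3 | intermediate
20 | tert-butyl 12-oxo-13,14,15,16-tetranorlabd-8(17)-en-19-oate | C=C1CC[C@@H]2[C@](C)(CCC[C@]2(C)C(=O)OC(C)(C)C)[C@H]1CC=O | intermediate
21 | methyl propiolate | C#CC(=O)OC | starting material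
22 | 19-tert-butyl 15-methyl (12S)-12-hydroxy-16-norlabd-8(17)-en-13-yne-15,19-dioate | C=C1CC[C@@H]2[C@](C)(CCC[C@]2(C)C(=O)OC(C)(C)C)[C@H]1C[C@H](O)C#CC(=O)OC | intermediate
23 | bis(trimethylsilyl) derivative of 24 (C19 silyl ester, C12 silyl ether) | C=C1CC[C@@H]2[C@](C)(CCC[C@]2(C)C(=O)O[Si](C)(C)C)[C@H]1C[C@H](O[Si](C)(C)C)C#CC(=O)OC | intermediate
24 | (12S)-12-hydroxy-15-methoxy-15-oxo-16-norlabd-8(17)-en-13-yn-19-oic acid | C=C1CC[C@@H]2[C@](C)(CCC[C@]2(C)C(=O)O)[C@H]1C[C@H](O)C#CC(=O)OC | intermediate
25 | (12S,13Z)-12-hydroxy-15-methoxy-15-oxolabda-8(17),13-dien-19-oic acid | C=C1CC[C@@H]2[C@](C)(CCC[C@]2(C)C(=O)O)[C@H]1C[C@H](O)/C(C)=C\C(=O)OC | intermediate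
26 | dilithium (12S,13Z)-12-hydroxylabda-8(17),13-diene-15,19-dioate | [Li+].[Li+].C=C1CC[C@@H]2[C@](C)(CCC[C@]2(C)C(=O)[O-])[C@H]1C[C@H](O)/C(C)=C\C(=O)[O-] | intermediate
27 | (4S,5R,9S,10R,12S,13Z)-12-hydroxylabda-8(17),13-diene-15,19-dioic acid | C=C1CC[C@@H]2[C@](C)(CCC[C@]2(C)C(=O)O)[C@H]1C[C@H](O)/C(C)=C\C(=O)O | target

## Step count and risks

Total steps: 15. Longest linear sequence: 15 steps (1 to 27).

Steps most likely to fail:

Step 8. β-Hydride elimination of the alkylpalladium homoenolate may outrun C–C reductive elimination, which would give the vinyl ketone and the detriflated enoate instead of ring B. The fallback sets out from 13 and closes the same bond from two electrophiles. N-Bromosuccinimide opens the cyclopropanol to the β-bromo ketone tert-butyl (3R)-3-[5-bromo-1-(1,3-dioxolan-2-yl)-3-oxopentan-2-yl]-3-methyl-2-{[(trifluoromethyl)sulfonyl]oxy}cyclohex-1-ene-1-carboxylate F1. A nickel-catalysed intramolecular reductive cross-electrophile coupling of the alkyl bromide with the alkenyl triflate (NiBr2·glyme, 4,4′-di-tert-butyl-2,2′-bipyridine, Mn powder, DMA, 40 °C) should then form C5–C6 through an alkyl radical captured at nickel. It comes back to the route at 14.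

Step 5. The α-branched silyl ketene acetal may be too hindered to reach the tetrasubstituted enol ether terminus, so that decomposition of the ester enolate competes with the [3,3] shift. The fallback sets out from 4, rearranges an unbranched ester and attaches C11–C12 afterwards. Acetylation (Ac2O, DMAP, Et3N) gives tert-butyl (1R)-1-acetoxy-3-methyl-2-oxocyclohexane-1-carboxylate F2. Silylation (TBSOTf, Et3N) gives tert-butyl (1R)-1-acetoxy-2-[(tert-butyldimethylsilyl)oxy]-3-methylcyclohex-2-ene-1-carboxylate F3. Ireland–Claisen rearrangement of the acetate followed by TMSCHN2 gives tert-butyl (3R)-2-[(tert-butyldimethylsilyl)oxy]-3-(2-methoxy-2-oxoethyl)-3-methylcyclohex-1-ene-1-carboxylate F4. Alkylation of its ester enolate at C9 (LiN(iPr)2, THF–DMPU, (1,3-dioxolan-2-yl)methyl trifluoromethanesulfonate) comes back to the route at 11.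

Step 9. Protonation at C5 may show poor facial selectivity, or a ketone enolate formed by lithium amide may be methylated at C7 or C9. The fallback sets out from 14 and separates reduction from alkylation. NaBH4 reduction gives tert-butyl (4aR)-5-[(1,3-dioxolan-2-yl)methyl]-6-hydroxy-4a-methyl-2,3,4,4a,5,6,7,8-octahydronaphthalene-1-carboxylate F5. Hydrogen-atom-transfer hydrogenation of the enoate (Mn(dpm)3, PhSiH3, tert-butyl hydroperoxide, isopropanol) should deliver hydrogen to C5 on the face away from C20 and give the trans-fused tert-butyl 5-[(1,3-dioxolan-2-yl)methyl]-6-hydroxy-4a-methyldecahydronaphthalene-1-carboxylate F6. Methylation of its ester enolate from the α-face (LiN(iPr)2 3 equiv, then MeI, with the C8 hydroxyl carried as its lithium alkoxide) comes back to the route at 16.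

Further compounds
F1 | step 8 | tert-butyl (3R)-3-[5-bromo-1-(1,3-dioxolan-2-yl)-3-oxopentan-2-yl]-3-methyl-2-{[(trifluoromethyl)sulfonyl]oxy}cyclohex-1-ene-1-carboxylate | CC(C)(C)OC(=O)C1=C(OS(=O)(=O)C(F)(F)F)[C@](C)(CCC1)C(CC2OCCO2)C(=O)CCBr
F2 | step 5 | tert-butyl (1R)-1-acetoxy-3-methyl-2-oxocyclohexane-1-carboxylate | CC1CCC[C@](OC(C)=O)(C(=O)OC(C)(C)C)C1=O
F3 | step 5 | tert-butyl (1R)-1-acetoxy-2-[(tert-butyldimethylsilyl)oxy]-3-methylcyclohex-2-ene-1-carboxylate | CC1=C(O[Si](C)(C)C(C)(C)C)[C@@](OC(C)=O)(C(=O)OC(C)(C)C)CCC1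
F4 | step 5 | tert-butyl (3R)-2-[(tert-butyldimethylsilyl)oxy]-3-(2-methoxy-2-oxoethyl)-3-methylcyclohex-1-ene-1-carboxylate | CC(C)(C)OC(=O)C1=C(O[Si](C)(C)C(C)(C)C)[C@](C)(CCC1)CC(=O)OC
F5 | step 9 | tert-butyl (4aR)-5-[(1,3-dioxolan-2-yl)methyl]-6-hydroxy-4a-methyl-2,3,4,4a,5,6,7,8-octahydronaphthalene-1-carboxylate | CC(C)(C)OC(=O)C1=C2CCC(O)C(CC3OCCO3)[C@@]2(C)CCC1
F6 | step 9 | tert-butyl 5-[(1,3-dioxolan-2-yl)methyl]-6-hydroxy-4a-methyldecahydronaphthalene-1-carboxylate (trans-fused, C1 epimers) | OC1CC[C@@H]2[C@](C)(CCCC2C(=O)OC(C)(C)C)C1CC3OCCO3
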